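## Retrosynthetic overview (labdane numbering)

1. The target comes from an acyclic C20 epoxy diol that already carries the butenolide. One Ti(III) radical cascade forms C4–C5 (ring A), then C9–C10 (ring B), and also creates the C8(17) methylene. This is the last step and uses no protecting groups.
2. The epoxy diol comes from a (Z)-2-ene-1,4-diol by OH-directed epoxidation, which fixes C3. That diol comes from a terminal (E)-1,3-diene by enantioselective 1,4-diboration/oxidation, which fixes C2 and installs O2 and O18 together.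
3. The diene comes from homofarnesyl butenolide by terminal allylic hydroxylation followed by 1,4-dehydration.
4. The butenolide comes from a Z-enol triflate and Bu3SnCH2OH. The triflate comes from methyl acetoacetate dianion and (E,E)-farnesyl bromide.
5. Ring order: butenolide (step 2), sacrificial oxirane (step 6), rings A and B together (step 7).

Assumption: positions are in labdane numbering (C18 = CH2OH carbon on C4, C19 = CH3 on C4, C17 = exocyclic CH2), and the ligand antipode in step 5 is the one that gives the 10S boronate (both antipodes are available from D- or L-tartrate).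

## Route

Step 1
Reactants: 1 methyl acetoacetate; 2 (2E,6E)-farnesyl bromide
Product: 4 methyl (2Z,6E,10E)-7,11,15-trimethyl-3-{[(trifluoromethyl)sulfonyl]oxy}hexadeca-2,6,10,14-tetraenoate, via beta-keto ester 3 (not isolated)
Conditions: 1, NaH then n-BuLi, THF, 0 °C; 2, 0 °C; then PhNTf2, 0 °C to rt
Reagents that add atoms: N-phenylbis(trifluoromethanesulfonimide), O=S(=O)(N(c1ccccc1)S(=O)(=O)C(F)(F)F)C(F)(F)F
Why: Weiler dianion gamma-alkylation is an SN2 reaction at the primary allylic bromide that keeps both E-alkenes, and the surviving metal-chelated enolate is O-triflated in the same pot, so OTf ends up cis to the ester (Z-enol triflate).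

Step 2
Reactants: 4 Z-enol triflate; 5 (tributylstannyl)methanol
Product: 7 4-[(3E,7E)-4,8,12-trimethyltrideca-3,7,11-trien-1-yl]furan-2(5H)-one, via hydroxymethyl enoate 6 (not isolated)
Conditions: Pd(PPh3)4 (5 mol %), LiCl (3 equiv), 1,4-dioxane, 90 °C
Reagents that add atoms: (tributylstannyl)methanol (5), OC[Sn](CCCC)(CCCC)CCCC
Why: Stille hydroxymethylation retains the vinyl triflate geometry, so the new CH2OH sits cis to CO2Me and lactonises spontaneously to the beta-substituted butenolide.

Step 3
Reactants: 7 homofarnesyl butenolide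
Product: 8 4-[(3E,7E,11E)-13-hydroxy-4,8,12-trimethyltrideca-3,7,11-trien-1-yl]furan-2(5H)-one
Conditions: SeO2 (10 mol %), salicylic acid (10 mol %), t-BuOOH (3 equiv), CH2Cl2, 0 °C to rt, stopped at about 60 % conversion (7 recycled)
Reagents that add atoms: tert-butyl hydroperoxide, CC(C)(C)OO (terminal oxygen source); selenium dioxide, O=[Se]=O (catalytic oxygen carrier)
Why: Catalytic SeO2 allylic hydroxylation (ene reaction then [2,3]-shift, Umbreit–Sharpless conditions) prefers the least hindered terminal isopropylidene, oxidises only its E-methyl group, and leaves the electron-poor butenolide alone.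

Step 4
Reactants: 8 terminal (E)-allylic alcohol
Product: 11 4-[(3E,7E,10E)-4,8,12-trimethyltrideca-3,7,10,12-tetraen-1-yl]furan-2(5H)-one, via sulfenate ester 9 (not isolated), via allylic sulfoxide 10 (not isolated)
Conditions: 2,4-(O2N)2C6H3SCl (1.2 equiv), Et3N (3 equiv), ClCH2CH2Cl, 0 °C then reflux
Reagents that add atoms: 2,4-dinitrobenzenesulfenyl chloride, ClSc1ccc(cc1[N+](=O)[O-])[N+](=O)[O-] (ArS unit present only in 9 and 10)
Why: In this Reich 1,4-dehydration, O-sulfenylation is followed by a sulfenate-to-sulfoxide [2,3]-shift (Mislow–Evans type) that places sulfur on C3, and thermal syn-elimination toward the only beta-hydrogens (C2–H) gives the (E)-1,3-diene.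

Step 5
Reactants: 11 terminal (E)-1,3-diene
Product: 13 4-[(3E,7E,10S,11Z)-10,13-dihydroxy-4,8,12-trimethyltrideca-3,7,11-trien-1-yl]furan-2(5H)-one, via bis(boronate) 12 (not isolated)
Conditions: Pt2(dba)3 (3 mol %), TADDOL-derived phenylphosphonite L* (6 mol %, antipode giving 10S), B2pin2 (1.05 equiv), THF, 60 °C; then 30 % H2O2, pH 7 phosphate buffer, THF, 0 °C to rt
Reagents that add atoms: bis(pinacolato)diboron, CC1(C)OB(OC1(C)C)B1OC(C)(C)C(C)(C)O1 (boryl groups of 12); hydrogen peroxide, OO (both new hydroxyl oxygens of 13)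
Why: Pt-catalysed enantioselective 1,4-diboration engages only the s-cis conjugated diene and leaves the isolated trisubstituted alkenes untouched; it sets C2 (chain C10, S) under ligand control with a Z-alkene, and buffered C–B oxidation proceeds with retention without opening the lactone.

Step 6
Reactants: 13 (S,Z)-ene-1,4-diol
Product: 14 4-{(3E,7E,10S)-10-hydroxy-10-[(2R,3S)-3-(hydroxymethyl)-3-methyloxiran-2-yl]-4,8-dimethyldeca-3,7-dien-1-yl}furan-2(5H)-one
Conditions: VO(acac)2 (5 mol %), t-BuOOH (1.2 equiv, decane), CH2Cl2, 0 °C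
Reagents that add atoms: tert-butyl hydroperoxide, CC(C)(C)OO
Why: Hydroxyl-directed vanadium epoxidation (Sharpless–Michaelson) oxidises only the doubly allylic alkene, and A(1,3) strain from the cis CH2OH holds C2–H in the alkene plane so oxygen arrives syn to the C2–OH, giving the threo epoxy alcohol and setting C3 (R in 14, which becomes 3S in the target).

Step 7
Reactants: 14 epoxy diol
Product: 15 4-{2-[(1R,4aS,5S,6S,7S,8aS)-6,7-dihydroxy-5-(hydroxymethyl)-5,8a-dimethyl-2-methylidenedecahydronaphthalen-1-yl]ethyl}furan-2(5H)-one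
Conditions: Cp2TiCl2 (3 equiv), Mn dust (8 equiv), degassed THF, rt (green Cp2TiCl); slow addition of 14 (final 0.01 M), rt, 3 h; 1 M HCl work-up
Reagents that add atoms: none
Why: In this titanocene(III) radical polyene bicyclisation (Nugent–RajanBabu epoxide homolysis), Cp2TiCl cleaves the tertiary C4–O bond with C3–O retained, the planar C4 radical closes 6-endo on C5=C10 and the C10 radical closes 6-endo on C9=C8 through a chair–chair array with C2–OH, C3–OTi, the larger Ti-coordinated CH2OH and the C9 side chain all equatorial (this sets C4, C5, C10 and C9), and the hindered C8 radical loses a C17 hydrogen to a second Cp2TiCl to give the exocyclic methylene.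

## Compound list

1 | methyl acetoacetate | COC(=O)CC(C)=O | starting material
2 | (2E,6E)-farnesyl bromide | CC(C)=CCC/C(C)=C/CC/C(C)=C/CBr | starting material
3 | methyl (6E,10E)-7,11,15-trimethyl-3-oxohexadeca-6,10,14-trienoate (present as its enolate, not isolated) | COC(=O)CC(=O)CC/C=C(C)/CC/C=C(C)/CCC=C(C)C | intermediate
4 | methyl (2Z,6E,10E)-7,11,15-trimethyl-3-{[(trifluoromethyl)sulfonyl]oxy}hexadeca-2,6,10,14-tetraenoate | COC(=O)/C=C(OS(=O)(=O)C(F)(F)F)/CC/C=C(C)/CC/C=C(C)/CCC=C(C)C | intermediate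
5 | (tributylstannyl)methanol | OC[Sn](CCCC)(CCCC)CCCC | starting material
6 | methyl (2Z,6E,10E)-3-(hydroxymethyl)-7,11,15-trimethylhexadeca-2,6,10,14-tetraenoate (not isolated) | COC(=O)/C=C(CO)/CC/C=C(C)/CC/C=C(C)/CCC=C(C)C | intermediate
7 | 4-[(3E,7E)-4,8,12-trimethyltrideca-3,7,11-trien-1-yl]furan-2(5H)-one | O=C1C=C(CC/C=C(C)/CC/C=C(C)/CCC=C(C)C)CO1 | intermediate
8 | 4-[(3E,7E,11E)-13-hydroxy-4,8,12-trimethyltrideca-3,7,11-trien-1-yl]furan-2(5H)-one | O=C1C=C(CC/C=C(C)/CC/C=C(C)/CC/C=C(\C)CO)CO1 | intermediate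
9 | 2,4-dinitrobenzenesulfenate ester of 8 (not isolated) | O=C1C=C(CC/C=C(C)/CC/C=C(C)/CC/C=C(\C)COSc2ccc(cc2[N+](=O)[O-])[N+](=O)[O-])CO1 | intermediate
10 | 4-[(3E,7E)-11-(2,4-dinitrophenylsulfinyl)-4,8,12-trimethyltrideca-3,7,12-trien-1-yl]furan-2(5H)-one (mixture of diastereomers at C and S, not isolated) | O=C1C=C(CC/C=C(C)/CC/C=C(C)/CCC(C(C)=C)S(=O)c2ccc(cc2[N+](=O)[O-])[N+](=O)[O-])CO1 | intermediate
11 | 4-[(3E,7E,10E)-4,8,12-trimethyltrideca-3,7,10,12-tetraen-1-yl]furan-2(5H)-one | O=C1C=C(CC/C=C(C)/CC/C=C(C)/C/C=C/C(C)=C)CO1 | intermediate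
12 | 4-[(3E,7E,10S,11Z)-4,8,12-trimethyl-10,13-bis(4,4,5,5-tetramethyl-1,3,2-dioxaborolan-2-yl)trideca-3,7,11-trien-1-yl]furan-2(5H)-one (not isolated) | O=C1C=C(CC/C=C(C)/CC/C=C(C)/C[C@H](B2OC(C)(C)C(C)(C)O2)/C=C(/C)CB2OC(C)(C)C(C)(C)O2)CO1 | intermediate
13 | 4-[(3E,7E,10S,11Z)-10,13-dihydroxy-4,8,12-trimethyltrideca-3,7,11-trien-1-yl]furan-2(5H)-one | O=C1C=C(CC/C=C(C)/CC/C=C(C)/C[C@H](O)/C=C(/C)CO)CO1 | intermediate
14 | 4-{(3E,7E,10S)-10-hydroxy-10-[(2R,3S)-3-(hydroxymethyl)-3-methyloxiran-2-yl]-4,8-dimethyldeca-3,7-dien-1-yl}furan-2(5H)-one | O=C1C=C(CC/C=C(C)/CC/C=C(C)/C[C@H](O)[C@H]2O[C@@]2(C)CO)CO1 | intermediate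
15 | 4-{2-[(1R,4aS,5S,6S,7S,8aS)-6,7-dihydroxy-5-(hydroxymethyl)-5,8a-dimethyl-2-methylidenedecahydronaphthalen-1-yl]ethyl}furan-2(5H)-one (CNP0254095.1) | C=C1CC[C@H]2[C@@](C)(C[C@H](O)[C@@H](O)[C@]2(C)CO)[C@@H]1CCC1=CC(=O)OC1 | target

## Totals and risks

Total step count: 7. Longest linear sequence: 7.

**Step 7 is the most likely to fail.**
- The two free hydroxyls can tie up titanium.
- The C4 facial selectivity rests on CH2OH being only moderately larger than CH3.
- The C8 radical could be reduced or intercepted before hydrogen loss.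

The fallback gives up the protecting-group-free end-game and steers the cascade sterically. Starting from 14, TBSCl/imidazole in DMF gives the bis(TBS) ether F1. In this compound no OH binds titanium and CH2OTBS is far larger than CH3. The titanocene(III) cascade on this substrate gives the bicyclic 2,18-bis(TBS) ether F2. HF·pyridine in THF then removes both silyl groups, and the route is rejoined at 15.

**Step 5 is next.** A 1,3-disubstituted diene may give lower ee or some 1,2-addition, and the butenolide is an unusual bystander for this catalyst. The fallback moves control of C2 from C–B bond formation to a reagent-controlled ketone reduction: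
- Starting from 11, achiral Ni(cod)2/PCy3-catalysed 1,4-diboration gives the racemic bis(boronate) F3.
- Buffered H2O2 converts it into the racemic (Z)-ene-diol F4.
- TBSCl/imidazole silylates only the primary hydroxyl, giving the racemic mono-TBS ether F5.
- MnO2 oxidises the secondary allylic alcohol to the (Z)-enone F6.
- (R)-Me-CBS with catecholborane in toluene at −78 °C gives the (10S)-alcohol mono-TBS ether F7.
- HF·pyridine then rejoins the route at 13.

**Step 4 is third.** The sulfenyl chloride can add to the electron-rich trisubstituted alkenes, and the sulfenate/sulfoxide equilibrium may drain slowly. The fallback replaces the sigmatropic/syn-elimination logic with pi-allyl palladium chemistry. Starting from 8, ClCO2Me/pyridine gives the allylic methyl carbonate F8. Pd(PPh3)4 in refluxing THF ionises it, and beta-hydride elimination from C2–H (the only position available) gives the (E)-diene. The route is rejoined at 11.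

## Further compounds

F1 | step 7 | 2,18-bis-O-(tert-butyldimethylsilyl) ether of 14 | O=C1C=C(CC/C=C(C)/CC/C=C(C)/C[C@H](O[Si](C)(C)C(C)(C)C)[C@H]2O[C@@]2(C)CO[Si](C)(C)C(C)(C)C)CO1
F2 | step 7 | 2,18-bis-O-(tert-butyldimethylsilyl) ether of 15 | C=C1CC[C@H]2[C@@](C)(C[C@H](O[Si](C)(C)C(C)(C)C)[C@@H](O)[C@]2(C)CO[Si](C)(C)C(C)(C)C)[C@@H]1CCC1=CC(=O)OC1
F3 | step 5 | racemic (3E,7E,11Z)-10,13-bis(pinacolboryl) compound (rac-12) | O=C1C=C(CC/C=C(C)/CC/C=C(C)/CC(B2OC(C)(C)C(C)(C)O2)/C=C(/C)CB2OC(C)(C)C(C)(C)O2)CO1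
F4 | step 5 | racemic (3E,7E,11Z)-10,13-diol (rac-13) | O=C1C=C(CC/C=C(C)/CC/C=C(C)/CC(O)/C=C(/C)CO)CO1
F5 | step 5 | racemic 13-O-(tert-butyldimethylsilyl) ether of the diol | O=C1C=C(CC/C=C(C)/CC/C=C(C)/CC(O)/C=C(/C)CO[Si](C)(C)C(C)(C)C)CO1
F6 | step 5 | (3E,7E,11Z)-13-(tert-butyldimethylsilyloxy)-10-oxo enone | O=C1C=C(CC/C=C(C)/CC/C=C(C)/CC(=O)/C=C(/C)CO[Si](C)(C)C(C)(C)C)CO1
F7 | step 5 | (10S)-13-O-(tert-butyldimethylsilyl) ether of 13 | O=C1C=C(CC/C=C(C)/CC/C=C(C)/C[C@H](O)/C=C(/C)CO[Si](C)(C)C(C)(C)C)CO1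
F8 | step 4 | methyl carbonate of 8 | O=C1C=C(CC/C=C(C)/CC/C=C(C)/CC/C=C(\C)COC(=O)OC)CO1
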